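**Retrosynthetic overview**
1. Ring A is made first, from acyclic pieces. Its C1–C6 bond is disconnected as a Michael addition of methyl 4-methoxyacetoacetate (1) to acrolein (2), and its C3–C4 bond as the aldol closure of the adduct (3 → 4).
2. Dehydration (5) and dehydrogenation give methyl 3-methoxysalicylate (6). The OMe group and the future ether oxygen both come from 1.
3. Both ring A bromines trace back to the free acid 7: C5–Br by substitution para to OH (8), and C1–Br by ipso bromodecarboxylation (9). The carboxyl carbon that activated the Michael donor therefore marks a bromine site.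
4. The diaryl ether C–O bond is disconnected by SNAr into 9 and 2-bromo-1-fluoro-4-nitrobenzene (10). Ring B is bought as an arene and joined last (11).
5. The 4'-bromine traces back to the nitro group through aniline 12 and a Sandmeyer reaction (13 → 14).

Assumption: 14 has no stereocentre and no resolvable axis, so it is one achiral compound and needs no enantiocontrol; ring A is numbered as in the name of 14 (C1 Br, C2 OAr, C3 OMe, C5 Br).

**Step 1**
Reactants: 1 methyl 4-methoxy-3-oxobutanoate (methyl 4-methoxyacetoacetate); 2 prop-2-enal (acrolein)
Product: 4 methyl 4-hydroxy-3-methoxy-2-oxocyclohexane-1-carboxylate (racemic diastereomer mixture), via Michael adduct 3 (not isolated)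
Conditions: NaOMe (5 mol %), MeOH, −10 °C, 2 added slowly to 1 (1.3 equiv), then rt, 16 h; AcOH quench
Reagents that add atoms: none
Why: Base-catalysed Michael addition of the doubly activated C2 carbon of 1 to acrolein forms the C1–C6 bond, and the tethered aldehyde is then captured by the methoxy-bearing carbon in a six-membered intramolecular aldol addition; the three new stereocentres form unselectively and are all erased by step 3.

**Step 2**
Reactants: 4 methyl 4-hydroxy-3-methoxy-2-oxocyclohexane-1-carboxylate
Product: 5 methyl 3-methoxy-2-oxocyclohex-3-ene-1-carboxylate (racemic; largely enolised)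
Conditions: p-TsOH·H2O (10 mol %), toluene, reflux (Dean–Stark), 2 h
Reagents that add atoms: none
Why: Acid-catalysed dehydration of the β-hydroxy ketone completes the aldol condensation (any 3 left in the crude closes to the same enone), and azeotropic removal of water protects the 2-methoxy enol ether from hydrolysis.

**Step 3**
Reactants: 5 methyl 3-methoxy-2-oxocyclohex-3-ene-1-carboxylate
Product: 6 methyl 2-hydroxy-3-methoxybenzoate
Conditions: DDQ (1.1 equiv), toluene, rt → 60 °C, 3 h
Reagents that add atoms: none
Why: In this dehydrogenative aromatisation the dienol tautomer of 5 is already a dihydroarene, so hydride abstraction by DDQ followed by proton loss gives the hydrogen-bonded salicylate and removes the last stereocentre.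

**Step 4**
Reactants: 6 methyl 2-hydroxy-3-methoxybenzoate
Product: 7 2-hydroxy-3-methoxybenzoic acid
Conditions: NaOH (4 equiv), MeOH/H2O 1:1, reflux, 4 h; then aq HCl to pH 1
Reagents that add atoms: sodium hydroxide, [Na+].[OH-]
Why: Saponification by acyl–oxygen cleavage with excess hydroxide at reflux overcomes the slow attack on the phenoxide ester, and the aryl methyl ether is inert.

**Step 5**
Reactants: 7 2-hydroxy-3-methoxybenzoic acid
Product: 8 5-bromo-2-hydroxy-3-methoxybenzoic acid
Conditions: Br2 (1.0 equiv), AcOH, 15 °C → rt, 2 h
Reagents that add atoms: bromine, BrBr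
Why: In this electrophilic aromatic bromination C5 is para to the strongest donor (OH) and meta to CO2H, and in water-free AcOH with one equivalent of Br2 the ipso pathway does not compete.

**Step 6**
Reactants: 8 5-bromo-2-hydroxy-3-methoxybenzoic acid
Product: 9 2,4-dibromo-6-methoxyphenol
Conditions: Br2 (1.0 equiv), NaOAc (3 equiv), AcOH/H2O 4:1, 0 °C → rt, 3 h
Reagents that add atoms: bromine, BrBr
Why: In this bromodecarboxylation of a salicylic acid, ipso attack ortho to the OH gives a bromodienone carboxylate that loses CO2 irreversibly, whereas C4 and C6 are meta to OH and each flanked by two substituents.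

**Step 7**
Reactants: 9 2,4-dibromo-6-methoxyphenol; 10 2-bromo-1-fluoro-4-nitrobenzene
Product: 11 1,5-dibromo-2-(2-bromo-4-nitrophenoxy)-3-methoxybenzene
Conditions: K2CO3 (2 equiv), DMF, 100 °C, 12 h, N2
Reagents that add atoms: none
Why: In this SNAr reaction via a Meisenheimer adduct, the fluoride para to NO2 is displaced even by the hindered phenoxide, while every C–Br bond (that of 10 is meta to NO2) is unactivated and survives.

**Step 8**
Reactants: 11 1,5-dibromo-2-(2-bromo-4-nitrophenoxy)-3-methoxybenzene
Product: 12 3-bromo-4-(2,4-dibromo-6-methoxyphenoxy)aniline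
Conditions: Fe powder (5 equiv), AcOH/EtOH 1:2, 70 °C, 2 h
Reagents that add atoms: none
Why: Béchamp-type dissolving-metal reduction of the nitro group is chemoselective and, unlike catalytic hydrogenation, touches neither the aryl bromides nor the ethers.

**Step 9**
Reactants: 12 3-bromo-4-(2,4-dibromo-6-methoxyphenoxy)aniline
Product: 14 1,5-dibromo-2-(2,4-dibromophenoxy)-3-methoxybenzene, via diazonium bromide 13 (not isolated)
Conditions: NaNO2 (1.1 equiv), 48 % aq HBr, AcOH, 0–5 °C, 30 min; then added to CuBr (1.2 equiv), 48 % aq HBr, 60 °C, 45 min
Reagents that add atoms: hydrobromic acid, Br (the new bromine; CuBr, [Cu]Br, carries it and is regenerated); sodium nitrite, [Na+].[O-]N=O (one N, held only in 13)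
Why: In this Sandmeyer reaction the unhindered aniline diazotises cleanly and CuBr-mediated electron transfer replaces N2 by Br exactly at C4', while the short time at 60 °C is too mild for HBr to cleave the methyl ether.

**Compound list**
1 | methyl 4-methoxy-3-oxobutanoate | COCC(=O)CC(=O)OC | starting material
2 | prop-2-enal (acrolein) | C=CC=O | starting material
3 | methyl 2-(2-methoxyacetyl)-5-oxopentanoate (racemic) | COCC(=O)C(CCC=O)C(=O)OC | intermediate
4 | methyl 4-hydroxy-3-methoxy-2-oxocyclohexane-1-carboxylate (racemic diastereomer mixture) | COC1C(O)CCC(C(=O)OC)C1=O | intermediate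
5 | methyl 3-methoxy-2-oxocyclohex-3-ene-1-carboxylate (racemic) | COC1=CCCC(C(=O)OC)C1=O | intermediate
6 | methyl 2-hydroxy-3-methoxybenzoate | COc1cccc(C(=O)OC)c1O | intermediate
7 | 2-hydroxy-3-methoxybenzoic acid | COc1cccc(C(=O)O)c1O | intermediate
8 | 5-bromo-2-hydroxy-3-methoxybenzoic acid | COc1cc(Br)cc(C(=O)O)c1O | intermediate
9 | 2,4-dibromo-6-methoxyphenol | COc1cc(Br)cc(Br)c1O | intermediate
10 | 2-bromo-1-fluoro-4-nitrobenzene | O=[N+]([O-])c1ccc(F)c(Br)c1 | starting material
11 | 1,5-dibromo-2-(2-bromo-4-nitrophenoxy)-3-methoxybenzene | COc1cc(Br)cc(Br)c1Oc1ccc([N+](=O)[O-])cc1Br | intermediate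
12 | 3-bromo-4-(2,4-dibromo-6-methoxyphenoxy)aniline | COc1cc(Br)cc(Br)c1Oc1ccc(N)cc1Br | intermediate
13 | 3-bromo-4-(2,4-dibromo-6-methoxyphenoxy)benzenediazonium bromide | COc1cc(Br)cc(Br)c1Oc1ccc([N+]#N)cc1Br.[Br-] | intermediate
14 | 1,5-dibromo-2-(2,4-dibromophenoxy)-3-methoxybenzene (achiral) | COc1cc(Br)cc(Br)c1Oc1ccc(Br)cc1Br | target

**Totals**
Total step count: 9.
Longest linear sequence: 9 steps (1 and 2 → 14; 10 is bought).

**Three steps most likely to fail**

Step 1. Acrolein may polymerise or add twice, and the ketol may close poorly. The fallback leaves the enal out and sets out from 1.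
- Silylation (Me3SiCl, Et3N, toluene, rt) gives methyl 4-methoxy-3-(trimethylsilyloxy)but-2-enoate F1.
- A second silylation (LDA, THF, −78 °C, then Me3SiCl) gives 1,4-dimethoxy-1,3-bis(trimethylsilyloxy)buta-1,3-diene F2.
- A TiCl4-mediated double Mukaiyama-type condensation of F2 with the symmetrical 1,1,3,3-tetramethoxypropane (CH2Cl2, −78 °C → rt, formal 3+3 cycloaromatisation) gives the arene directly.
- This comes back to the route at 6, and 3, 4, 5 and the DDQ oxidation are bypassed.

Step 6. Bromine may enter C4 or C6 of 8, or oxidise the product, instead of displacing CO2. The fallback separates loss of CO2 from bromination and sets out from 7.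
- Metal-free thermal protodecarboxylation (quinoline, 200 °C) gives 2-methoxyphenol F3.
- OH-directed double bromination (Br2 2.0 equiv, AcOH, 0 °C → rt) comes back to the route at 9.
- Compound 8 is then not needed.

Step 9. Hydrodediazoniation or phenol formation may compete with bromide transfer. In the fallback, ring B arrives with both bromines already in place.
- 1,3-Dibromobenzene is coupled with iodyl sulfate (from I2 and KIO3 in conc. H2SO4) and precipitated with NaCl as bis(2,4-dibromophenyl)iodonium chloride F4.
- Setting out from 9, metal-free O-arylation with this trivalent iodine reagent (NaOH, H2O/1,4-dioxane, reflux) comes back to the route at 14.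
- Compounds 10, 11, 12 and 13 drop out.

**Further compounds**
F1 | step 1 | methyl 4-methoxy-3-(trimethylsilyloxy)but-2-enoate (E/Z mixture) | COCC(=CC(=O)OC)O[Si](C)(C)C
F2 | step 1 | 1,4-dimethoxy-1,3-bis(trimethylsilyloxy)buta-1,3-diene (E/Z mixture) | COC=C(O[Si](C)(C)C)C=C(OC)O[Si](C)(C)C
F3 | step 6 | 2-methoxyphenol | COc1ccccc1O
F4 | step 9 | bis(2,4-dibromophenyl)iodonium chloride | Brc1ccc([I+]c2ccc(Br)cc2Br)c(Br)c1.[Cl-]
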